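**Plan**
- Retrosynthesis: the two benzyl ethers come off last. Ring A is then cut at C4a–C5 and C8–C8a into a 5-sulfinyl-2,3-dihydropyran-4-one (ring C with C2 and C3 in place) and a 2-benzyloxy-1,3-dimethoxy-1-silyloxybutadiene. Ring C is cut at C2–C3 and O1–C6 into the benzylated aldehyde and Danishefsky's diene.
- Enabling feature: ring A carries oxygen on C5, C6, C7 and C8a and hydrogen only on C8. This is a 1,2,3-trioxygenated butadiene (C5–C8) laid over the C4a=C8a enol-ether bond of the pyranone.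
- Forward order: ring C by catalytic asymmetric hetero-Diels–Alder, C3 oxygenation and methylation, C5 sulfenylation and oxidation, ring A by cycloaddition–aromatisation, hydrogenolysis.
- Stereochemistry: C2 from the chiral titanium BINOLate; C3 by substrate control (oxidant anti to the C2 aryl group, giving the trans isomer, which is also the more stable one); ring A formation creates no stereocentre.

Key step: step 11

Assumption: (S)-BINOL/Ti(OiPr)4 is taken to give the (2S)-pyranone of step 2, by analogy with benzaldehyde in this catalyst system; should the sense prove opposite, (R)-BINOL is used and nothing else changes.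

Remark: the sulfoxide and the transient chloro sulfide and cycloadduct are epimer mixtures at centres that are destroyed later (sulfur; C5/C6 of the chloro sulfide; C4a/C5/C8a of the adduct), so their SMILES leave these centres open.

**Route**

Step 1
Reactants: 1 3-hydroxy-4,5-dimethoxybenzaldehyde
Product: 2 3-(benzyloxy)-4,5-dimethoxybenzaldehyde
Conditions: BnBr, K2CO3, DMF, rt
Reagents that add atoms: benzyl bromide, BrCc1ccccc1
Why: Williamson etherification masks the only phenol as a benzyl ether that should survive every later step and fall together with the ring A benzyl ether at the end.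

Step 2
Reactants: 2 3-(benzyloxy)-4,5-dimethoxybenzaldehyde; 3 (E)-1-methoxy-3-(trimethylsilyloxy)buta-1,3-diene (Danishefsky's diene)
Product: 5 (2S)-2-[3-(benzyloxy)-4,5-dimethoxyphenyl]-2,3-dihydro-4H-pyran-4-one, via Mukaiyama aldol silyl ether 4 (not isolated)
Conditions: (S)-BINOL (20 mol %), Ti(OiPr)4 (10 mol %), 4 Å MS, Et2O, −20 °C; then TFA, CH2Cl2, 0 °C
Reagents that add atoms: none
Why: Formal hetero-Diels–Alder reaction (BINOL–titanium-catalysed Mukaiyama aldol addition, then acid cyclisation with loss of methanol and the silyl group); the chiral tetravalent titanium BINOLate selects one aldehyde face and so sets C2, and the aldehyde should be about as electrophilic as benzaldehyde because its para-methoxy group is twisted out of conjugation by two ortho neighbours.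

Step 3
Reactants: 5 (2S)-2-[3-(benzyloxy)-4,5-dimethoxyphenyl]-2,3-dihydro-4H-pyran-4-one
Product: 8 (2R,3R)-2-[3-(benzyloxy)-4,5-dimethoxyphenyl]-3-hydroxy-2,3-dihydro-4H-pyran-4-one, via 4-silyloxy-2H-pyran 6 (not isolated), via 3-silyloxy ketone 7 (not isolated)
Conditions: TMSOTf, Et3N, CH2Cl2, 0 °C; crude 6, mCPBA, CH2Cl2–hexane, −20 °C; then 1 M HCl, THF, 0 °C
Reagents that add atoms: 3-chloroperoxybenzoic acid (mCPBA), OOC(=O)c1cccc(Cl)c1
Why: Rubottom oxidation: soft enolisation is possible only at C3, and the peracid should epoxidise the silyl enol ether bond of the cross-conjugated dienol ether on the face opposite the adjacent C2 aryl group, so that after silyl migration and hydrolysis the hydroxyl is trans to the aryl group (the C2 descriptor changes from S to R only because C3 now outranks the aryl carbon).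

Step 4
Reactants: 8 (2R,3R)-2-[3-(benzyloxy)-4,5-dimethoxyphenyl]-3-hydroxy-2,3-dihydro-4H-pyran-4-one
Product: 9 (2R,3R)-2-[3-(benzyloxy)-4,5-dimethoxyphenyl]-3-methoxy-2,3-dihydro-4H-pyran-4-one
Conditions: MeI, Ag2O, 4 Å MS, CH2Cl2, rt, dark
Reagents that add atoms: iodomethane, CI
Why: Purdie methylation of the secondary alcohol under near-neutral conditions that should not enolise the ketone; the trans isomer is also the thermodynamically preferred one, so C3 is not at risk.

Step 5
Reactants: 9 (2R,3R)-2-[3-(benzyloxy)-4,5-dimethoxyphenyl]-3-methoxy-2,3-dihydro-4H-pyran-4-one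
Product: 11 (2R,3R)-2-[3-(benzyloxy)-4,5-dimethoxyphenyl]-3-methoxy-5-(phenylsulfanyl)-2,3-dihydro-4H-pyran-4-one, via chloro sulfide adduct 10 (not isolated)
Conditions: PhSCl (1.05 equiv), CH2Cl2, −78 → 0 °C; then Et3N, 0 °C → rt
Reagents that add atoms: benzenesulfenyl chloride, ClSc1ccccc1
Why: Sulfenyl chloride addition to the enol ether bond C5=C6 (sulfur to the nucleophilic C5, chloride to C6) followed by amine-induced dehydrochlorination, the sequence known for dihydropyran and other enol ethers; Et3N should not enolise the ketone towards C3.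

Step 6
Reactants: 11 (2R,3R)-2-[3-(benzyloxy)-4,5-dimethoxyphenyl]-3-methoxy-5-(phenylsulfanyl)-2,3-dihydro-4H-pyran-4-one
Product: 12 (2R,3R)-2-[3-(benzyloxy)-4,5-dimethoxyphenyl]-3-methoxy-5-(phenylsulfinyl)-2,3-dihydro-4H-pyran-4-one
Conditions: mCPBA (1.0 equiv), CH2Cl2, −78 °C
Reagents that add atoms: 3-chloroperoxybenzoic acid (mCPBA), OOC(=O)c1cccc(Cl)c1
Why: Chemoselective sulfide-to-sulfoxide oxidation with one equivalent of peracid; the push–pull alkene and the aryl rings should be inert, the vinylic sulfoxide has no β-hydrogen on sp3 carbon and so should be stable, and the sulfur configuration is left open because sulfur is expelled in step 11.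

Step 7
Reactants: 13 methyl acetoacetate
Product: 14 methyl 2-diazo-3-oxobutanoate
Conditions: 4-acetamidobenzenesulfonyl azide, Et3N, MeCN, 0 °C → rt
Reagents that add atoms: 4-acetamidobenzenesulfonyl azide, CC(=O)Nc1ccc(cc1)S(=O)(=O)N=[N+]=[N-]
Why: Regitz diazo transfer to the active methylene group.

Step 8
Reactants: 14 methyl 2-diazo-3-oxobutanoate
Product: 15 methyl 2-(benzyloxy)-3-oxobutanoate
Conditions: Rh2(OAc)4 (1 mol %), BnOH (1.5 equiv), PhH, 80 °C
Reagents that add atoms: benzyl alcohol, OCc1ccccc1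
Why: Rh2(OAc)4-catalysed carbenoid O–H insertion into benzyl alcohol places the future C6 oxygen, already benzyl-protected, on C2 of the acetoacetate.

Step 9
Reactants: 15 methyl 2-(benzyloxy)-3-oxobutanoate
Product: 17 methyl 2-(benzyloxy)-3-methoxybut-2-enoate, via dimethyl ketal 16 (not isolated)
Conditions: HC(OMe)3, H2SO4 (cat.), MeOH, rt; then TsOH (cat.), 120 °C, MeOH distilled off
Reagents that add atoms: trimethyl orthoformate, COC(OC)OC
Why: Acid-catalysed ketalisation and thermal loss of methanol to the conjugated enol ether, as for other 3-methoxycrotonate diene precursors; the alkene geometry is irrelevant, and any non-conjugated isomer would give the same dienolate in step 10.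

Step 10
Reactants: 17 methyl 2-(benzyloxy)-3-methoxybut-2-enoate
Product: 19 2-(benzyloxy)-1,3-dimethoxy-1-(trimethylsilyloxy)buta-1,3-diene, via lithium dienolate 18 (not isolated)
Conditions: LiN(iPr)2 (LDA), THF, −78 °C; then Me3SiCl, −78 °C → rt; used crude
Reagents that add atoms: chlorotrimethylsilane, C[Si](C)(C)Cl
Why: γ-Deprotonation of the β-methoxy enoate (only the C4 methyl carries an acidic hydrogen) gives the extended dienolate, which is silylated on oxygen to the vinylketene silyl acetal.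

Step 11
Reactants: 12 (2R,3R)-2-[3-(benzyloxy)-4,5-dimethoxyphenyl]-3-methoxy-5-(phenylsulfinyl)-2,3-dihydro-4H-pyran-4-one; 19 2-(benzyloxy)-1,3-dimethoxy-1-(trimethylsilyloxy)buta-1,3-diene
Product: 22 (2R,3R)-6-(benzyloxy)-2-[3-(benzyloxy)-4,5-dimethoxyphenyl]-5-hydroxy-3,7-dimethoxychroman-4-one, via cis-fused sulfinyl cycloadduct 20 (not isolated), via 5,8-dihydro silyl ketal 21 (not isolated)
Conditions: 19 (2.5 equiv), PhMe, rt → 80 °C; then SiO2
Reagents that add atoms: none
Why: Proposed new method: the electron-rich vinylketene acetal 19 should add across the sulfinyl-activated C5=C6 bond of 12 (C4a=C8a of the flavanone) in a normal-demand [4+2] cycloaddition (concerted but asynchronous, at the limit Mukaiyama–Michael addition then ring closure), after which syn-elimination of benzenesulfenic acid from 20 (sulfoxide on C4a and hydrogen on C8a on the same face) and loss of methoxytrimethylsilane from the C5 ketal of 21 leave a cyclohexadienone that tautomerises to the C5 phenol. The closest known reactions are the benzannulations of 1,3-dialkoxy-1-silyloxybutadienes with halo- or sulfinylquinones and with 3-acceptor-substituted chromones and the cycloaddition–sulfoxide elimination of 2-sulfinylcycloalkenones, whereas a 5-sulfinyl-2,3-dihydropyran-4-one has not been used as the dienophile. Ring A is closed by the intermolecular cycloaddition itself, which forms C4a–C5 and C8–C8a in one operation without a tether, and is then aromatised. No new stereocentre survives, since C4a, C5 and C8a become sp2, so facial and endo/exo selectivity do not matter and C2 and C3 are untouched under neutral thermal conditions. Only regioselectivity is needed: the nucleophilic CH2 terminus of the diene pairs with C6 of 12, the enone β-carbon made electrophilic by carbonyl and sulfinyl groups, and the only β-hydrogen available to the sulfoxide is on C8a, so elimination can only restore the C4a=C8a bond.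

Step 12
Reactants: 22 (2R,3R)-6-(benzyloxy)-2-[3-(benzyloxy)-4,5-dimethoxyphenyl]-5-hydroxy-3,7-dimethoxychroman-4-one
Product: 23 (2R,3R)-5,6-dihydroxy-2-(3-hydroxy-4,5-dimethoxyphenyl)-3,7-dimethoxychroman-4-one
Conditions: H2 (1 atm), 10% Pd/C, EtOAc–MeOH, rt
Reagents that add atoms: none
Why: Hydrogenolysis of the two aryl benzyl ethers; the aryl ketone, the methyl ethers and the ring C2–O bond should survive if the reaction is stopped after uptake of two equivalents of hydrogen, and no stereocentre is touched.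

**Compound list**

1 | 3-hydroxy-4,5-dimethoxybenzaldehyde | COc1cc(C=O)cc(O)c1OC | starting material
2 | 3-(benzyloxy)-4,5-dimethoxybenzaldehyde | COc1cc(C=O)cc(OCc2ccccc2)c1OC | intermediate
3 | (E)-1-methoxy-3-(trimethylsilyloxy)buta-1,3-diene (Danishefsky's diene) | CO/C=C/C(=C)O[Si](C)(C)C | starting material
4 | (1E,5S)-5-[3-(benzyloxy)-4,5-dimethoxyphenyl]-1-methoxy-5-(trimethylsilyloxy)pent-1-en-3-one (formed in situ) | CO/C=C/C(=O)C[C@H](O[Si](C)(C)C)c1cc(OCc2ccccc2)c(OC)c(OC)c1 | intermediate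
5 | (2S)-2-[3-(benzyloxy)-4,5-dimethoxyphenyl]-2,3-dihydro-4H-pyran-4-one | C1=CC(=O)C[C@@H](c2cc(OCc3ccccc3)c(OC)c(OC)c2)O1 | intermediate
6 | {[(2S)-2-[3-(benzyloxy)-4,5-dimethoxyphenyl]-2H-pyran-4-yl]oxy}trimethylsilane (formed in situ) | C[Si](C)(C)OC1=C[C@@H](c2cc(OCc3ccccc3)c(OC)c(OC)c2)OC=C1 | intermediate
7 | (2R,3R)-2-[3-(benzyloxy)-4,5-dimethoxyphenyl]-3-(trimethylsilyloxy)-2,3-dihydro-4H-pyran-4-one (formed in situ) | C1=CC(=O)[C@H](O[Si](C)(C)C)[C@@H](c2cc(OCc3ccccc3)c(OC)c(OC)c2)O1 | intermediate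
8 | (2R,3R)-2-[3-(benzyloxy)-4,5-dimethoxyphenyl]-3-hydroxy-2,3-dihydro-4H-pyran-4-one | C1=CC(=O)[C@H](O)[C@@H](c2cc(OCc3ccccc3)c(OC)c(OC)c2)O1 | intermediate
9 | (2R,3R)-2-[3-(benzyloxy)-4,5-dimethoxyphenyl]-3-methoxy-2,3-dihydro-4H-pyran-4-one | C1=CC(=O)[C@H](OC)[C@@H](c2cc(OCc3ccccc3)c(OC)c(OC)c2)O1 | intermediate
10 | (2R,3R)-2-[3-(benzyloxy)-4,5-dimethoxyphenyl]-6-chloro-3-methoxy-5-(phenylsulfanyl)tetrahydro-4H-pyran-4-one (C5/C6 epimers; formed in situ) | ClC1C(Sc2ccccc2)C(=O)[C@H](OC)[C@@H](c2cc(OCc3ccccc3)c(OC)c(OC)c2)O1 | intermediate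
11 | (2R,3R)-2-[3-(benzyloxy)-4,5-dimethoxyphenyl]-3-methoxy-5-(phenylsulfanyl)-2,3-dihydro-4H-pyran-4-one | C1=C(Sc2ccccc2)C(=O)[C@H](OC)[C@@H](c2cc(OCc3ccccc3)c(OC)c(OC)c2)O1 | intermediate
12 | (2R,3R)-2-[3-(benzyloxy)-4,5-dimethoxyphenyl]-3-methoxy-5-(phenylsulfinyl)-2,3-dihydro-4H-pyran-4-one (both sulfur epimers) | C1=C(S(=O)c2ccccc2)C(=O)[C@H](OC)[C@@H](c2cc(OCc3ccccc3)c(OC)c(OC)c2)O1 | intermediate
13 | methyl acetoacetate | CC(=O)CC(=O)OC | starting material
14 | methyl 2-diazo-3-oxobutanoate | CC(=O)C(=[N+]=[N-])C(=O)OC | intermediate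
15 | methyl 2-(benzyloxy)-3-oxobutanoate (racemic) | CC(=O)C(OCc1ccccc1)C(=O)OC | intermediate
16 | methyl 2-(benzyloxy)-3,3-dimethoxybutanoate (racemic; formed in situ) | COC(C)(OC)C(OCc1ccccc1)C(=O)OC | intermediate
17 | methyl 2-(benzyloxy)-3-methoxybut-2-enoate (E/Z mixture) | COC(C)=C(OCc1ccccc1)C(=O)OC | intermediate
18 | lithium 2-(benzyloxy)-1,3-dimethoxybuta-1,3-dien-1-olate (formed in situ) | [Li+].[O-]C(OC)=C(OCc1ccccc1)C(OC)=C | intermediate
19 | 2-(benzyloxy)-1,3-dimethoxy-1-(trimethylsilyloxy)buta-1,3-diene | C=C(OC)C(OCc1ccccc1)=C(OC)O[Si](C)(C)C | intermediate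
20 | (2R,3R)-6-(benzyloxy)-2-[3-(benzyloxy)-4,5-dimethoxyphenyl]-3,5,7-trimethoxy-4a-(phenylsulfinyl)-5-(trimethylsilyloxy)-2,3,4a,5,8,8a-hexahydro-4H-chromen-4-one (cis-fused; epimers at C4a/C5/C8a and sulfur; formed in situ) | COC1=C(OCc3ccccc3)C(OC)(O[Si](C)(C)C)C2(S(=O)c3ccccc3)C(=O)[C@H](OC)[C@@H](c3cc(OCc4ccccc4)c(OC)c(OC)c3)OC2C1 | intermediate
21 | (2R,3R)-6-(benzyloxy)-2-[3-(benzyloxy)-4,5-dimethoxyphenyl]-3,5,7-trimethoxy-5-(trimethylsilyloxy)-2,3,5,8-tetrahydro-4H-chromen-4-one (C5 epimers; formed in situ) | COC1=C(OCc3ccccc3)C(OC)(O[Si](C)(C)C)C2=C(C1)O[C@H](c3cc(OCc4ccccc4)c(OC)c(OC)c3)[C@@H](OC)C2=O | intermediate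
22 | (2R,3R)-6-(benzyloxy)-2-[3-(benzyloxy)-4,5-dimethoxyphenyl]-5-hydroxy-3,7-dimethoxychroman-4-one | COc1cc2c(c(O)c1OCc1ccccc1)C(=O)[C@H](OC)[C@@H](c1cc(OCc3ccccc3)c(OC)c(OC)c1)O2 | intermediate
23 | (2R,3R)-5,6-dihydroxy-2-(3-hydroxy-4,5-dimethoxyphenyl)-3,7-dimethoxychroman-4-one | COc1cc2c(c(O)c1O)C(=O)[C@H](OC)[C@@H](c1cc(O)c(OC)c(OC)c1)O2 | target

**Step count**

Total: 12 steps. Longest linear sequence: 8 steps (steps 1–6, 11, 12); the diene branch (steps 7–10) joins at step 11.

**Steps most likely to fail**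

Step 11. The vinylogous-ester dienophile may react too slowly, so that the diene is consumed by desilylation or by silyl transfer to the sulfoxide oxygen before cycloaddition. Fallback by known chemistry, setting out from 2 and returning at 23:
- Elbs persulfate oxidation (K2S2O8, aq NaOH) of commercial 1-(2-hydroxy-4,6-dimethoxyphenyl)ethanone would give potassium 3-acetyl-4-hydroxy-2,6-dimethoxyphenyl sulfate F1, and acid hydrolysis would give 1-(3,6-dihydroxy-2,4-dimethoxyphenyl)ethanone F2.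
- Benzylation of the non-chelated hydroxyl (BnBr, K2CO3, acetone) would give 1-[3-(benzyloxy)-6-hydroxy-2,4-dimethoxyphenyl]ethanone F3, and MOMCl/iPr2NEt would give 1-[3-(benzyloxy)-2,4-dimethoxy-6-(methoxymethoxy)phenyl]ethanone F4.
- Claisen–Schmidt condensation of F4 with 2 (KOH, EtOH) would give (E)-1-[3-(benzyloxy)-2,4-dimethoxy-6-(methoxymethoxy)phenyl]-3-[3-(benzyloxy)-4,5-dimethoxyphenyl]prop-2-en-1-one F5.
- Juliá–Colonna epoxidation (poly-L-leucine, urea–H2O2, DBU, THF) would give [3-(benzyloxy)-2,4-dimethoxy-6-(methoxymethoxy)phenyl][(2R,3S)-3-[3-(benzyloxy)-4,5-dimethoxyphenyl]oxiran-2-yl]methanone F6.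
- HCl/MeOH would remove the MOM group and let the freed phenol open the epoxide at the benzylic carbon with inversion, giving (2R,3R)-6-(benzyloxy)-2-[3-(benzyloxy)-4,5-dimethoxyphenyl]-3-hydroxy-5,7-dimethoxychroman-4-one F7.
- MeI/Ag2O would give (2R,3R)-6-(benzyloxy)-2-[3-(benzyloxy)-4,5-dimethoxyphenyl]-3,5,7-trimethoxychroman-4-one F8, and BCl3 with pentamethylbenzene (CH2Cl2, −78 → 0 °C) would cleave the chelated 5-O-methyl group and both benzyl ethers to give 23.

Step 5. The sulfenyl chloride may attack the electron-rich aryl ring in competition with C5, or dehydrochlorination may be incomplete. Fallback from 9, returning at 11: α-iodination of the enone (I2, pyridine, CH2Cl2) would give (2R,3R)-2-[3-(benzyloxy)-4,5-dimethoxyphenyl]-5-iodo-3-methoxy-2,3-dihydro-4H-pyran-4-one F9, and palladium-catalysed C–S coupling (PhSH, Pd2(dba)3, Xantphos, iPr2NEt, dioxane, 80 °C) would give 11.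

Step 3. Facial selectivity of the epoxidation may be poor, or the dienol silyl ether may hydrolyse back to 5 before it is oxidised. Fallback from 5, returning at 8: α′-acetoxylation with Mn(OAc)3·2H2O (PhH, reflux, water removed), which is known to give the trans product on 2-substituted dihydropyranones, would give (2R,3R)-2-[3-(benzyloxy)-4,5-dimethoxyphenyl]-4-oxo-3,4-dihydro-2H-pyran-3-yl acetate F10, and mild methanolysis (K2CO3 cat., MeOH, 0 °C) would give 8.

**Further compounds**

F1 | step 11 | potassium 3-acetyl-4-hydroxy-2,6-dimethoxyphenyl sulfate | CC(=O)c1c(O)cc(OC)c(OS(=O)(=O)[O-])c1OC.[K+]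
F2 | step 11 | 1-(3,6-dihydroxy-2,4-dimethoxyphenyl)ethanone | CC(=O)c1c(O)cc(OC)c(O)c1OC
F3 | step 11 | 1-[3-(benzyloxy)-6-hydroxy-2,4-dimethoxyphenyl]ethanone | CC(=O)c1c(O)cc(OC)c(OCc2ccccc2)c1OC
F4 | step 11 | 1-[3-(benzyloxy)-2,4-dimethoxy-6-(methoxymethoxy)phenyl]ethanone | CC(=O)c1c(OCOC)cc(OC)c(OCc2ccccc2)c1OC
F5 | step 11 | (E)-1-[3-(benzyloxy)-2,4-dimethoxy-6-(methoxymethoxy)phenyl]-3-[3-(benzyloxy)-4,5-dimethoxyphenyl]prop-2-en-1-one | COCOc1cc(OC)c(OCc2ccccc2)c(OC)c1C(=O)/C=C/c1cc(OCc2ccccc2)c(OC)c(OC)c1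
F6 | step 11 | [3-(benzyloxy)-2,4-dimethoxy-6-(methoxymethoxy)phenyl][(2R,3S)-3-[3-(benzyloxy)-4,5-dimethoxyphenyl]oxiran-2-yl]methanone | COCOc1cc(OC)c(OCc2ccccc2)c(OC)c1C(=O)[C@@H]1O[C@H]1c1cc(OCc2ccccc2)c(OC)c(OC)c1
F7 | step 11 | (2R,3R)-6-(benzyloxy)-2-[3-(benzyloxy)-4,5-dimethoxyphenyl]-3-hydroxy-5,7-dimethoxychroman-4-one | COc1cc2c(c(OC)c1OCc1ccccc1)C(=O)[C@H](O)[C@@H](c1cc(OCc3ccccc3)c(OC)c(OC)c1)O2
F8 | step 11 | (2R,3R)-6-(benzyloxy)-2-[3-(benzyloxy)-4,5-dimethoxyphenyl]-3,5,7-trimethoxychroman-4-one | COc1cc2c(c(OC)c1OCc1ccccc1)C(=O)[C@H](OC)[C@@H](c1cc(OCc3ccccc3)c(OC)c(OC)c1)O2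
F9 | step 5 | (2R,3R)-2-[3-(benzyloxy)-4,5-dimethoxyphenyl]-5-iodo-3-methoxy-2,3-dihydro-4H-pyran-4-one | C1=C(I)C(=O)[C@H](OC)[C@@H](c2cc(OCc3ccccc3)c(OC)c(OC)c2)O1
F10 | step 3 | (2R,3R)-2-[3-(benzyloxy)-4,5-dimethoxyphenyl]-4-oxo-3,4-dihydro-2H-pyran-3-yl acetate | C1=CC(=O)[C@H](OC(C)=O)[C@@H](c2cc(OCc3ccccc3)c(OC)c(OC)c2)O1
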